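**Plan**

- Retrosynthesis: the six benzyl ethers come off last. The C4 ketone and the C3 hemiketal hydroxyl are traced back to the C3=C4 enol ether of a 2H-chromene, and then O1–C2 and C4–C4a are cut in one operation.
- Enabling feature: ring A (the phloroglucinol ring) carries both O1 and C4a. C2=C3, with O7' on C3, is the 2,3-double bond of a furan fused to kaempferol at O7'/C8', and C4 is the formyl carbon on that furan. The cut therefore gives a phenol and a 3-arylbenzofuran-2-carbaldehyde.
- Forward: kaempferol → 7-OH triacetate → 8-iodide → furan ring by one-pot alkynylation/arylative cyclisation → benzyl ethers and aldehyde → pyran ring by phenol–aldehyde annulation → oxidation at C3/C4 → hydrogenolysis.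
- Stereochemistry: C2 (R) is set by the chiral phosphoric acid in the ring closure. C3 (S) follows from C2, because the five-membered ring can only be cis-fused.

Key step: step 7

Remark: the new chromanone half is numbered as a flavanone (O1, C2, C3, C4, C4a, C8a; ring A) and kaempferol atoms carry primes once the halves are joined; 3,5-bis(benzyloxy)phenol, 3,3-diethoxyprop-1-yne and 1-(benzyloxy)-4-iodobenzene are taken as purchased.

**Route**

Step 1
Reactants: 1 kaempferol
Product: 2 kaempferol 3,5,7,4'-tetraacetate
Conditions: Ac2O, pyridine, DMAP (cat.), 60 °C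
Reagents that add atoms: acetic anhydride CC(=O)OC(C)=O
Why: Exhaustive O-acylation (nucleophilic catalysis by DMAP) should esterify all four hydroxyls, warming being needed only for the chelated 5-OH.

Step 2
Reactants: 2 kaempferol 3,5,7,4'-tetraacetate
Product: 3 kaempferol 3,5,4'-triacetate (7-OH free)
Conditions: PhSH, imidazole, NMP, 0 °C to rt
Reagents that add atoms: none
Why: Imidazole-mediated thiolysis should remove only the 7-acetate, the ester of the most acidic phenol (para to the C4 carbonyl) and hence the best leaving group, as in the known selective 7-O-deacetylation of peracetylated flavonoids.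

Step 3
Reactants: 3 kaempferol 3,5,4'-triacetate
Product: 4 8-iodokaempferol 3,5,4'-triacetate (7-OH free)
Conditions: NIS, DMF, 0 °C to rt
Reagents that add atoms: N-iodosuccinimide O=C1CCC(=O)N1I
Why: Electrophilic aromatic iodination ortho to the only free phenol should go to the angular C8, the usual site for 7-hydroxychromones, since C6 is flanked by the deactivating 5-acetoxy group.

Step 4
Reactants: 4 8-iodokaempferol 3,5,4'-triacetate; 5 3,3-diethoxyprop-1-yne; 6 1-(benzyloxy)-4-iodobenzene
Product: 8 3,5-diacetoxy-2-(4-acetoxyphenyl)-9-[4-(benzyloxy)phenyl]-8-(diethoxymethyl)-4H-furo[2,3-h]chromen-4-one, via alkynylphenol 7 (not isolated)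
Conditions: PdCl2(PPh3)2 (cat.), CuI (cat.), Et3N, THF, 40 °C; then 6, MeCN, 90 °C
Reagents that add atoms: none
Why: Sonogashira coupling gives the ortho-alkynylphenol, and the arylpalladium iodide from 6 then triggers anti-oxypalladation by O7 and reductive elimination (Cacchi-type arylative cyclisation in a one-pot three-component benzofuran synthesis), which places the aryl group on the carbon bonded to C8 and the acetal carbon next to O7 without regiochemical ambiguity.

Step 5
Reactants: 8 triacetate acetal
Product: 10 3,5-bis(benzyloxy)-2,9-bis[4-(benzyloxy)phenyl]-8-(diethoxymethyl)-4H-furo[2,3-h]chromen-4-one, via furochromenone triol 9 (not isolated)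
Conditions: K2CO3, MeOH–THF, rt, argon; evaporate; then BnBr, K2CO3, DMF, 70 °C
Reagents that add atoms: benzyl bromide BrCc1ccccc1
Why: Base-catalysed methanolysis of the three aryl acetates followed by Williamson benzylation should exchange the esters for benzyl ethers in one flask, the basic medium leaving the diethyl acetal untouched and the heating serving the chelated 5-OH.

Step 6
Reactants: 10 tribenzyl acetal
Product: 11 3,5-bis(benzyloxy)-2,9-bis[4-(benzyloxy)phenyl]-4-oxo-4H-furo[2,3-h]chromene-8-carbaldehyde
Conditions: 1 M HCl, THF, rt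
Reagents that add atoms: water O
Why: Acid-catalysed acetal hydrolysis should free the aldehyde under conditions to which benzyl aryl ethers and the chromone are inert.

Step 7
Reactants: 11 furochromenone aldehyde; 12 3,5-bis(benzyloxy)phenol
Product: 15 (2R)-hexabenzyl furo-fused 2H-chromene (C3=C4 enol ether), via carbinol 13 (not isolated), via ortho-quinone methide 14 (not isolated)
Conditions: TRIP (10 mol%, the enantiomer selected for the 2R chromene), 4 Å MS, CH2Cl2, −20 to 0 °C, 12 added slowly
Reagents that add atoms: none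
Why: Proposed new method: the phosphoric acid, hydrogen-bonded to both partners, should guide the phenol ortho carbon onto the activated formyl group (Friedel–Crafts hydroxyalkylation, C4–C4a) and then ionise carbinol 13 to ortho-quinone methide 14, which is equally a phosphate-paired cation spread from C4 to C2 across the furan double bond. The pyran ring (ring C) closes by thermal oxa-6π electrocyclisation of the 1-oxatriene O1=C8a–C4a=C4–C3=C2 (seen from the cation, a 6-endo attack of the phenol oxygen on C2), which restores the benzenoid ring A at the price of the weak furan aromaticity of a benzofuran and forms O1–C2. The closest known reactions are the phenol–enal formal [3+3] chromene synthesis, chiral phosphoric acid substitutions of 2-indolylmethanols at the ring 3-position and ion-pair allylic substitution to 2H-chromenes; new here is that the 2,3-bond of a 3-arylbenzofuran serves as the terminal alkene and stays dearomatised. The single new stereocentre, C2, is set in the closure by the chiral phosphate bound to the quinone methide oxygen, which shields one face of C2; the TRIP enantiomer that delivers the 2R product would be chosen by trial. Ortho rather than para attack is secured by two-point hydrogen bonding of phenol OH and aldehyde to the catalyst (para adducts cannot cyclise and can revert), and a second arylation at C4 is held back because closure is intramolecular and the phenol is kept at low concentration. An aldehyde rather than a ketone is used so that C4 carries the hydrogen of the chromene and the C3=C4 enol ether is left to take up the remaining oxidation.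

Step 8
Reactants: 15 (2R)-chromene
Product: 17 (2R,3R)-3,4-diol hexabenzyl ether (C3 hemiketal; C4 epimers), via enol ether epoxide 16 (not isolated)
Conditions: DMDO, acetone–CH2Cl2, −40 °C; then H2O, THF, pH 7 buffer, 0 °C
Reagents that add atoms: dimethyldioxirane CC1(C)OO1; water O
Why: Dioxirane epoxidation should pick the aryl enol ether, by far the most electron-rich alkene present, and water should open the glycal-like epoxide through the cation shared by C3 (O7'-stabilised) and C4 (benzylic to ring A); the C3 hydroxyl ends cis to the C2 aryl because the dihydrofuran can only be cis-fused and the hemiketal equilibrates, so C2 controls C3, while both C4 epimers converge in step 9.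

Step 9
Reactants: 17 diol
Product: 18 (2R,3S)-hexabenzyl ether of the target (C3 hemiketal, C4 ketone)
Conditions: Dess–Martin periodinane, pyridine, CH2Cl2, 0 °C to rt
Reagents that add atoms: none
Why: Dess–Martin oxidation should convert the secondary benzylic C4 alcohol into the ketone while the tertiary hemiketal hydroxyl cannot be oxidised, the pyridine buffer protecting the hemiketal and the C2–O1 bond from acid.

Step 10
Reactants: 18 hexabenzyl ether
Product: 19 target compound (2R,3S)
Conditions: H2 (1 atm), Pd(OH)2/C, THF–MeOH, rt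
Reagents that add atoms: none
Why: Catalytic hydrogenolysis should cleave the six benzyl aryl ethers under neutral conditions, with the flavonol, the aryl ketone and the fully substituted C2–O1 bond reacting far more slowly at one atmosphere, so that neither stereocentre is touched.

**Compound list**

1 | kaempferol | O=c1c(O)c(-c2ccc(O)cc2)oc2cc(O)cc(O)c12 | starting material
2 | kaempferol 3,5,7,4'-tetraacetate | O=c1c(OC(C)=O)c(-c2ccc(OC(C)=O)cc2)oc2cc(OC(C)=O)cc(OC(C)=O)c12 | intermediate
3 | kaempferol 3,5,4'-triacetate (7-OH free) | O=c1c(OC(C)=O)c(-c2ccc(OC(C)=O)cc2)oc2cc(O)cc(OC(C)=O)c12 | intermediate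
4 | 8-iodokaempferol 3,5,4'-triacetate (7-OH free) | O=c1c(OC(C)=O)c(-c2ccc(OC(C)=O)cc2)oc2c(I)c(O)cc(OC(C)=O)c12 | intermediate
5 | 3,3-diethoxyprop-1-yne | C#CC(OCC)OCC | starting material
6 | 1-(benzyloxy)-4-iodobenzene | Ic1ccc(OCc2ccccc2)cc1 | starting material
7 | 8-(3,3-diethoxyprop-1-ynyl)kaempferol 3,5,4'-triacetate (alkynylphenol, not isolated) | O=c1c(OC(C)=O)c(-c2ccc(OC(C)=O)cc2)oc2c(C#CC(OCC)OCC)c(O)cc(OC(C)=O)c12 | intermediate
8 | 3,5-diacetoxy-2-(4-acetoxyphenyl)-9-[4-(benzyloxy)phenyl]-8-(diethoxymethyl)-4H-furo[2,3-h]chromen-4-one | CCOC(OCC)c1oc2cc(OC(C)=O)c3c(=O)c(OC(C)=O)c(-c4ccc(OC(C)=O)cc4)oc3c2c1-c1ccc(OCc2ccccc2)cc1 | intermediate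
9 | 9-[4-(benzyloxy)phenyl]-8-(diethoxymethyl)-3,5-dihydroxy-2-(4-hydroxyphenyl)-4H-furo[2,3-h]chromen-4-one (triol, not isolated) | CCOC(OCC)c1oc2cc(O)c3c(=O)c(O)c(-c4ccc(O)cc4)oc3c2c1-c1ccc(OCc2ccccc2)cc1 | intermediate
10 | 3,5-bis(benzyloxy)-2,9-bis[4-(benzyloxy)phenyl]-8-(diethoxymethyl)-4H-furo[2,3-h]chromen-4-one | CCOC(OCC)c1oc2cc(OCc3ccccc3)c3c(=O)c(OCc4ccccc4)c(-c4ccc(OCc5ccccc5)cc4)oc3c2c1-c1ccc(OCc2ccccc2)cc1 | intermediate
11 | 3,5-bis(benzyloxy)-2,9-bis[4-(benzyloxy)phenyl]-4-oxo-4H-furo[2,3-h]chromene-8-carbaldehyde (key-step precursor) | O=Cc1oc2cc(OCc3ccccc3)c3c(=O)c(OCc4ccccc4)c(-c4ccc(OCc5ccccc5)cc4)oc3c2c1-c1ccc(OCc2ccccc2)cc1 | intermediate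
12 | 3,5-bis(benzyloxy)phenol | Oc1cc(OCc2ccccc2)cc(OCc2ccccc2)c1 | starting material
13 | [2-hydroxy-4,6-bis(benzyloxy)phenyl](furochromenon-8-yl)methanol, carbinol from 11 and 12 (either configuration at the carbinol carbon; not isolated) | OC(c1c(O)cc(OCc2ccccc2)cc1OCc1ccccc1)c1oc2cc(OCc3ccccc3)c3c(=O)c(OCc4ccccc4)c(-c4ccc(OCc5ccccc5)cc4)oc3c2c1-c1ccc(OCc2ccccc2)cc1 | intermediate
14 | ortho-quinone methide, 3,5-bis(benzyloxy)-6-(furochromenon-8-ylmethylidene)cyclohexa-2,4-dienone, Z (furyl cis to the carbonyl; not isolated) | O=C1C=C(OCc2ccccc2)C=C(OCc2ccccc2)/C1=C/c1oc2cc(OCc3ccccc3)c3c(=O)c(OCc4ccccc4)c(-c4ccc(OCc5ccccc5)cc4)oc3c2c1-c1ccc(OCc2ccccc2)cc1 | intermediate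
15 | (2R)-2H-chromene: 5,7-bis(benzyloxy)-2-[4-(benzyloxy)phenyl] ring system with C3=C4 enol ether, C2 bonded to C8' and C3 to O7' of 3',5',4''-tri-O-benzylkaempferol (key-step product) | C1c2c(OCc3ccccc3)cc(OCc3ccccc3)cc2O[C@]2(c3ccc(OCc4ccccc4)cc3)c3c(cc(OCc4ccccc4)c4c(=O)c(OCc5ccccc5)c(-c5ccc(OCc6ccccc6)cc5)oc34)OC2=1 | intermediate
16 | C3–C4 epoxide of 15 (2R; epoxide face not specified, not isolated) | C1(O2)c3c(OCc4ccccc4)cc(OCc4ccccc4)cc3O[C@]3(c4ccc(OCc5ccccc5)cc4)c4c(cc(OCc6ccccc6)c5c(=O)c(OCc6ccccc6)c(-c6ccc(OCc7ccccc7)cc6)oc45)OC123 | intermediate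
17 | (2R,3R)-3,4-diol hexabenzyl ether: C3 hemiketal hydroxyl cis to the C2 aryl, C4 secondary alcohol as epimer mixture | OC1c2c(OCc3ccccc3)cc(OCc3ccccc3)cc2O[C@]2(c3ccc(OCc4ccccc4)cc3)c3c(cc(OCc4ccccc4)c4c(=O)c(OCc5ccccc5)c(-c5ccc(OCc6ccccc6)cc5)oc34)O[C@]12O | intermediate
18 | (2R,3S)-hexabenzyl ether of the target (C4 ketone, C3 hemiketal) | O=C1c2c(OCc3ccccc3)cc(OCc3ccccc3)cc2O[C@]2(c3ccc(OCc4ccccc4)cc3)c3c(cc(OCc4ccccc4)c4c(=O)c(OCc5ccccc5)c(-c5ccc(OCc6ccccc6)cc5)oc34)O[C@]12O | intermediate
19 | CNP0314633.1, (2R,3S) | O=C1c2c(O)cc(O)cc2O[C@]2(c3ccc(O)cc3)c3c(cc(O)c4c(=O)c(O)c(-c5ccc(O)cc5)oc34)O[C@]12O | target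

**Step count and risks**

Total step count: 10. Longest linear sequence: 10 steps (kaempferol 1 to target 19).

Steps most likely to fail:

1. Step 7 (proposed new method). A second phenol may add to the C4 cation faster than O1 closes onto the hindered, fully substituted C2, or the phenol may attack through its para carbon. The chromene may also reopen, by retro-6π opening or acid ionisation of the doubly benzylic C2–O1 bond, and so lose its configuration at C2; for that reason 15 should be kept cold and oxidised without delay. Fallback with known chemistry, setting out from aldehyde 11 and phenol 12 and returning at 18: the bromomagnesium phenoxide of 12 (EtMgBr, toluene) is added to 11 in an ortho-specific hydroxyalkylation, which gives carbinol 13 as an isolated racemate. MnO2 in CH2Cl2 oxidises it to the 2-aroylbenzofuran ketone F1. DMDO then epoxidises the furan double bond to benzofuran epoxide F2, whose benzylic C–O bond is opened in the flask by the neighbouring phenol, as in the ring closure of an Algar–Flynn–Oyamada dihydroflavonol synthesis. This forms O1–C2 and leaves the epoxide oxygen as the C3 hemiketal hydroxyl, giving racemic cis-fused hexabenzyl ketone F3. Preparative HPLC on a chiral stationary phase delivers 18, and the route resumes at step 10.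

2. Step 4. Copper- or base-promoted cycloisomerisation of alkynylphenol 7 may outrun its capture by the arylpalladium iodide, leaving the furan without its 9-aryl group, and acetates may be lost to the amine at 90 °C. Fallback, setting out from 4 and 5 and returning at 8: Sonogashira coupling at 60 °C with deliberate cycloisomerisation gives the 9-unsubstituted furochromenone F4. NBS in DMF brominates the furan β-position to give bromofuran F5. Suzuki coupling with 4-(benzyloxy)phenylboronic acid under anhydrous fluoride conditions (PdCl2(dppf), CsF, dioxane, 80 °C), which spare aryl acetates, gives 8.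

3. Step 8. The epoxide may collapse by hydride shift from C4 to C3 or by re-elimination instead of taking up water, and surplus dioxirane may attack the flavonol double bond or benzylic C–H bonds. Fallback, setting out from 15 and returning at 17: syn-dihydroxylation with catalytic OsO4 and NMO in acetone–water delivers both oxygens in one concerted event, without a cationic intermediate, and gives diol 17 directly.

Further compounds
F1 | step 7 | [2-hydroxy-4,6-bis(benzyloxy)phenyl] furochromenon-8-yl ketone (2-aroylbenzofuran) | O=C(c1c(O)cc(OCc2ccccc2)cc1OCc1ccccc1)c1oc2cc(OCc3ccccc3)c3c(=O)c(OCc4ccccc4)c(-c4ccc(OCc5ccccc5)cc4)oc3c2c1-c1ccc(OCc2ccccc2)cc1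
F2 | step 7 | epoxide of the furan 8,9-double bond of F1 (transient) | O=C(c1c(O)cc(OCc2ccccc2)cc1OCc1ccccc1)C12OC1(c1ccc(OCc3ccccc3)cc1)c1c(O2)cc(OCc3ccccc3)c2c(=O)c(OCc3ccccc3)c(-c3ccc(OCc4ccccc4)cc3)oc12
F3 | step 7 | racemic cis-fused hexabenzyl ketone (18 together with its enantiomer) | O=C1c2c(OCc3ccccc3)cc(OCc3ccccc3)cc2OC2(c3ccc(OCc4ccccc4)cc3)c3c(cc(OCc4ccccc4)c4c(=O)c(OCc5ccccc5)c(-c5ccc(OCc6ccccc6)cc5)oc34)OC12O
F4 | step 4 | 3,5-diacetoxy-2-(4-acetoxyphenyl)-8-(diethoxymethyl)-4H-furo[2,3-h]chromen-4-one | CCOC(OCC)c1oc2cc(OC(C)=O)c3c(=O)c(OC(C)=O)c(-c4ccc(OC(C)=O)cc4)oc3c2c1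
F5 | step 4 | 9-bromo-3,5-diacetoxy-2-(4-acetoxyphenyl)-8-(diethoxymethyl)-4H-furo[2,3-h]chromen-4-one | CCOC(OCC)c1oc2cc(OC(C)=O)c3c(=O)c(OC(C)=O)c(-c4ccc(OC(C)=O)cc4)oc3c2c1Br
F0 | step 8 | none | none
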